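**Retrosynthetic overview**
1. The target has one ring, a 1,2-dioxane (O1, O2, C3 bearing CH2CO2H, C4 bearing CH3, C5H2, quaternary C6). The last C–C bond (C3–CH2CO2R) comes from axial addition of a silyl ketene acetal to the cyclic peroxycarbenium ion of a 3-silyloxy-1,2-dioxane, followed by ester hydrolysis.
2. The 1,2-dioxane is closed in one operation by a formal [3+3] annulation that forms C5–C6 and O2–C3. The partners are an acyclic silylperoxy ketal (C6 with its O1–O2 unit and the complete diene side chain) and an enantiopure 2-methylcyclopropyl silyl ether (C3–C4–C5).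
3. Enabling feature: C6 is a fully substituted ring carbon carrying O1–O2, a methyl group and a CH2R chain, so it is a methyl ketone carbon in disguise and gives a tertiary peroxycarbenium ion. C3–C4–C5, with oxygen on C3 and an unsubstituted C5H2, is a ring-opened cyclopropanol (a homoenolate), and the C4 methine survives untouched.
4. The side-chain ketone comes from two catalytic asymmetric conjugate additions of alkenylboron reagents (to crotonaldehyde, then to pent-3-en-2-one), linked by alkyne homologation and hydroboration.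
5. The cyclopropyl ether comes from (1S,2S)-2-methylcyclopropanecarboxylic acid via the methyl ketone and a Baeyer–Villiger oxidation.

Key step: step 9

Assumption: (1S,2S)-2-methylcyclopropane-1-carboxylic acid (12) is taken as a commercially available single enantiomer.
Remark: in steps 1 and 3 the catalyst enantiomer named is the one the usual face-selection model assigns to the stated configuration; if the sense proves opposite, the mirror-image catalyst is used and nothing else changes.

**Step 1**
Reactants: 1 (2E)-but-2-enal; 2 potassium trifluoro[(E)-2-phenylethenyl]borate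
Product: 3 (3S,4E)-3-methyl-5-phenylpent-4-enal
Conditions: (2R,5R)-5-benzyl-2-tert-butyl-3-methylimidazolidin-4-one·HCl (20 mol%), HF (1 equiv), DME, −20 °C
Reagents that add atoms: none
Why: Iminium activation of the enal and addition of the alkenyltrifluoroborate to the β-carbon from the unshielded face (organocatalytic Friedel–Crafts-type conjugate alkenylation) sets C3 as S with retention of the E-styryl geometry.

**Step 2**
Reactants: 3 (3S,4E)-3-methyl-5-phenylpent-4-enal
Product: 4 [(1E,3S)-3-methylhex-1-en-5-yn-1-yl]benzene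
Conditions: dimethyl (1-diazo-2-oxopropyl)phosphonate, K2CO3, MeOH, 0 °C to rt
Reagents that add atoms: dimethyl (1-diazo-2-oxopropyl)phosphonate, CC(=O)C(=[N+]=[N-])P(=O)(OC)OC
Why: Seyferth–Gilbert homologation with the Ohira–Bestmann reagent turns the aldehyde into the terminal alkyne under mild base, and the stereocentre, being β to the carbonyl, cannot epimerise.

**Step 3**
Reactants: 4 [(1E,3S)-3-methylhex-1-en-5-yn-1-yl]benzene; 5 catecholborane; 6 (3E)-pent-3-en-2-one
Product: 8 (4R,5E,8S,9E)-4,8-dimethyl-10-phenyldeca-5,9-dien-2-one, via alkenyl catecholboronate 7 (not isolated)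
Conditions: 5 (neat), 70 °C; then 6 (3 equiv), Rh(acac)(C2H4)2 (3 mol%), (S)-BINAP, Et3N, dioxane/H2O 10:1, 100 °C
Reagents that add atoms: none
Why: syn-Hydroboration of the terminal alkyne gives the (E)-alkenylborane, whose alkenyl group the BINAP–rhodium catalyst transfers to the β-carbon of the E-enone (rhodium-catalysed asymmetric conjugate addition, Hayashi–Miyaura reaction), the ligand setting the new C4 centre as R with retention of the E geometry.

**Step 4**
Reactants: 8 (4R,5E,8S,9E)-4,8-dimethyl-10-phenyldeca-5,9-dien-2-one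
Product: 10 [(1E,3S,5E,7R)-9-hydroperoxy-9-methoxy-3,7-dimethyldeca-1,5-dien-1-yl]benzene (both C9 epimers), via dimethyl ketal 9 (not isolated)
Conditions: HC(OMe)3, PPTS (cat.), MeOH, rt; evaporate; then anhydrous H2O2 in Et2O, PPTS (cat.), 0 °C
Reagents that add atoms: trimethyl orthoformate, COC(OC)OC; hydrogen peroxide, OO
Why: Acid-catalysed ketalisation and then exchange of one methoxy group for OOH through an oxocarbenium ion (perhydrolysis of a ketal) give the hydroperoxy ketal, whose new ketal centre is an unselected mixture that the key step erases.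

**Step 5**
Reactants: 10 [(1E,3S,5E,7R)-9-hydroperoxy-9-methoxy-3,7-dimethyldeca-1,5-dien-1-yl]benzene
Product: 11 triethyl{[(4R,5E,8S,9E)-2-methoxy-4,8-dimethyl-10-phenyldeca-5,9-dien-2-yl]peroxy}silane (both C2 epimers)
Conditions: Et3SiCl, imidazole, CH2Cl2, 0 °C
Reagents that add atoms: chlorotriethylsilane, CC[Si](Cl)(CC)CC
Why: O-Silylation of the hydroperoxide (silyl ether formation) removes the acidic OOH proton and installs the silyl group that later leaves as the electrofuge at ring closure.

**Step 6**
Reactants: 12 (1S,2S)-2-methylcyclopropane-1-carboxylic acid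
Product: 13 1-[(1S,2S)-2-methylcyclopropyl]ethan-1-one
Conditions: MeLi (2.2 equiv), Et2O, 0 °C to rt; then aq. HCl
Reagents that add atoms: methyllithium, [Li]C
Why: Deprotonation and addition of methyllithium give a stable dilithium gem-diolate that collapses to the methyl ketone on work-up (ketone synthesis from a carboxylic acid and an organolithium) without touching the ring stereocentres.

**Step 7**
Reactants: 13 1-[(1S,2S)-2-methylcyclopropyl]ethan-1-one
Product: 14 (1S,2S)-2-methylcyclopropyl acetate
Conditions: CF3CO3H (from (CF3CO)2O and urea·H2O2), Na2HPO4, CH2Cl2, 0 °C to rt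
Reagents that add atoms: trifluoroperacetic acid, OOC(=O)C(F)(F)F
Why: In the Baeyer–Villiger oxidation the cyclopropyl group migrates in preference to methyl and with retention of configuration, giving the cyclopropyl acetate.

**Step 8**
Reactants: 14 (1S,2S)-2-methylcyclopropyl acetate
Product: 16 triethyl{[(1S,2S)-2-methylcyclopropyl]oxy}silane, via lithium cyclopropanolate 15 (not isolated)
Conditions: MeLi (2.1 equiv), Et2O, −78 to 0 °C; then Et3SiCl (2.3 equiv), THF, 0 °C to rt
Reagents that add atoms: chlorotriethylsilane, CC[Si](Cl)(CC)CC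
Why: Methyllithium cleaves the acetate to the lithium cyclopropanolate (acyl cleavage by an organolithium), which is silylated in the same flask before it can ring-open, giving the donor cyclopropane with both centres unchanged.

**Step 9**
Reactants: 11 triethyl{[(4R,5E,8S,9E)-2-methoxy-4,8-dimethyl-10-phenyldeca-5,9-dien-2-yl]peroxy}silane; 16 triethyl{[(1S,2S)-2-methylcyclopropyl]oxy}silane
Product: 19 triethyl{[(4S,6R)-4,6-dimethyl-6-[(2R,3E,6S,7E)-2,6-dimethyl-8-phenylocta-3,7-dien-1-yl]-1,2-dioxan-3-yl]oxy}silane (both C3 anomers), via silylperoxycarbenium triflate 17 (not isolated), via ring-opened silyloxocarbenium triflate 18 (not isolated)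
Conditions: 16 (3 equiv), Et3SiOTf (20 mol%), 2,6-di-tert-butyl-4-methylpyridine (30 mol%), 4 Å sieves, CH2Cl2, −78 to −40 °C; Et3N quench
Reagents that add atoms: none
Why: Proposed new method: Et3SiOTf abstracts methoxide from either ketal epimer of 11 to give the planar silylperoxycarbenium ion 17, and the oxygen-activated C1–C3 σ bond of cyclopropyl ether 16 attacks it through the unsubstituted CH2 carbon (the carbon at which electrophiles open 2-substituted cyclopropanol derivatives), which forms the C5–C6 bond and leaves the silyloxocarbenium ion 18. The silylperoxy oxygen then adds to C3 and gives up Et3Si+ (which regenerates Et3SiOTf), forming the O2–C3 bond; the closest known reactions are the Lewis-acid annulation of silylperoxycarbenium ions with alkenes to 1,2-dioxolanes and the formal [3+3] annulations of donor-substituted cyclopropanes with 1,3-dipoles, the cyclopropane acting here as the one-carbon homologue of the alkene. The 1,2-dioxane closes in the 6-exo-trig mode, oxygen attacking the exocyclic C3=O+ bond. C4 is carried unchanged from 16 (its C–H bond is not touched) and C3 arises as an anomeric mixture that step 10 erases. C6 is set when the C5–C6 bond forms: in the compact chair-like arrangement in which the developing C3 cation is already held by the peroxide oxygen, the C4 methyl is equatorial and the cation geometry with the β-branched chain anti to the O–O bond puts that chain equatorial and the C6 methyl axial, which is 6R. The step needs capture of 17 by 16 faster than by the chain alkenes (secured by the excess of the σ-donor at −78 °C, the poor nucleophilicity of the 1,2-dialkyl alkene and the remoteness of the styrene) and this C6 face selectivity, which rests only on the preference of the chain over methyl for the equatorial site and is therefore the weakest point; the 6S isomer is a diastereomer and separable.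

**Step 10**
Reactants: 19 triethyl{[(4S,6R)-4,6-dimethyl-6-[(2R,3E,6S,7E)-2,6-dimethyl-8-phenylocta-3,7-dien-1-yl]-1,2-dioxan-3-yl]oxy}silane; 20 tert-butyl[(1-methoxyethenyl)oxy]dimethylsilane
Product: 22 methyl 2-[(3S,4S,6R)-4,6-dimethyl-6-[(2R,3E,6S,7E)-2,6-dimethyl-8-phenylocta-3,7-dien-1-yl]-1,2-dioxan-3-yl]acetate, via cyclic peroxycarbenium triflate 21 (not isolated)
Conditions: 20 (3 equiv), t-BuMe2SiOTf (20 mol%), CH2Cl2, −78 °C; NaHCO3 quench
Reagents that add atoms: none
Why: The silyl triflate ionises the anomeric silyloxy group to the cyclic peroxycarbenium ion 21, whose half-chair is fixed by the C6 quaternary centre (chain equatorial) and the pseudo-equatorial C4 methyl, and the silyl ketene acetal attacks C3 axially through a chair-like transition state (Mukaiyama-type addition to a cyclic peroxy acetal), giving the 3,4-cis product with 3S configuration from either anomer of 19.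

**Step 11**
Reactants: 22 methyl 2-[(3S,4S,6R)-4,6-dimethyl-6-[(2R,3E,6S,7E)-2,6-dimethyl-8-phenylocta-3,7-dien-1-yl]-1,2-dioxan-3-yl]acetate
Product: 23 2-[(3S,4S,6R)-4,6-dimethyl-6-[(2R,3E,6S,7E)-2,6-dimethyl-8-phenylocta-3,7-dien-1-yl]-1,2-dioxan-3-yl]acetic acid
Conditions: LiOH, THF/H2O 3:1, 0 °C to rt; then 1 M HCl to pH 3
Reagents that add atoms: lithium hydroxide, [Li+].[OH-]
Why: Saponification (acyl–oxygen cleavage by hydroxide) is faster than α-deprotonation of the ester, so the C3–O bond and the base-stable dialkyl peroxide stay intact and acidification gives the acid.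

**Compound list**
1 | (2E)-but-2-enal | C/C=C/C=O | starting material
2 | potassium trifluoro[(E)-2-phenylethenyl]borate | [K+].F[B-](F)(F)/C=C/c1ccccc1 | starting material
3 | (3S,4E)-3-methyl-5-phenylpent-4-enal | C[C@H](/C=C/c1ccccc1)CC=O | intermediate
4 | [(1E,3S)-3-methylhex-1-en-5-yn-1-yl]benzene | C[C@H](/C=C/c1ccccc1)CC#C | intermediate
5 | catecholborane (2H-1,3,2-benzodioxaborole) | B1Oc2ccccc2O1 | starting material
6 | (3E)-pent-3-en-2-one | C/C=C/C(C)=O | starting material
7 | 2-[(1E,4S,5E)-4-methyl-6-phenylhexa-1,5-dien-1-yl]-2H-1,3,2-benzodioxaborole | C[C@H](/C=C/c1ccccc1)C/C=C/B1Oc2ccccc2O1 | intermediate (not isolated)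
8 | (4R,5E,8S,9E)-4,8-dimethyl-10-phenyldeca-5,9-dien-2-one | C[C@H](/C=C/c1ccccc1)C/C=C/[C@H](C)CC(C)=O | intermediate
9 | [(1E,3S,5E,7R)-9,9-dimethoxy-3,7-dimethyldeca-1,5-dien-1-yl]benzene | C[C@H](/C=C/c1ccccc1)C/C=C/[C@H](C)CC(C)(OC)OC | intermediate (not isolated)
10 | [(1E,3S,5E,7R)-9-hydroperoxy-9-methoxy-3,7-dimethyldeca-1,5-dien-1-yl]benzene, both C9 epimers | C[C@H](/C=C/c1ccccc1)C/C=C/[C@H](C)CC(C)(OC)OO | intermediate
11 | triethyl{[(4R,5E,8S,9E)-2-methoxy-4,8-dimethyl-10-phenyldeca-5,9-dien-2-yl]peroxy}silane, both C2 epimers | C[C@H](/C=C/c1ccccc1)C/C=C/[C@H](C)CC(C)(OC)OO[Si](CC)(CC)CC | intermediate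
12 | (1S,2S)-2-methylcyclopropane-1-carboxylic acid | C[C@H]1C[C@@H]1C(=O)O | starting material
13 | 1-[(1S,2S)-2-methylcyclopropyl]ethan-1-one | C[C@H]1C[C@@H]1C(C)=O | intermediate
14 | (1S,2S)-2-methylcyclopropyl acetate | C[C@H]1C[C@@H]1OC(C)=O | intermediate
15 | lithium (1S,2S)-2-methylcyclopropan-1-olate | [Li+].C[C@H]1C[C@@H]1[O-] | intermediate (not isolated)
16 | triethyl{[(1S,2S)-2-methylcyclopropyl]oxy}silane | C[C@H]1C[C@@H]1O[Si](CC)(CC)CC | intermediate
17 | [(4R,5E,8S,9E)-4,8-dimethyl-10-phenyldeca-5,9-dien-2-ylidene][(triethylsilyl)oxy]oxonium trifluoromethanesulfonate | C[C@H](/C=C/c1ccccc1)C/C=C/[C@H](C)CC(C)=[O+]O[Si](CC)(CC)CC.[O-]S(=O)(=O)C(F)(F)F | intermediate (not isolated)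
18 | {(2S,4R,6R,7E,10S,11E)-2,4,6,10-tetramethyl-12-phenyl-4-[(triethylsilyl)peroxy]dodeca-7,11-dien-1-ylidene}(triethylsilyl)oxonium trifluoromethanesulfonate | C[C@H](/C=C/c1ccccc1)C/C=C/[C@H](C)C[C@](OO[Si](CC)(CC)CC)(C)C[C@H](C)C=[O+][Si](CC)(CC)CC.[O-]S(=O)(=O)C(F)(F)F | intermediate (not isolated)
19 | triethyl{[(4S,6R)-4,6-dimethyl-6-[(2R,3E,6S,7E)-2,6-dimethyl-8-phenylocta-3,7-dien-1-yl]-1,2-dioxan-3-yl]oxy}silane, both C3 anomers | C[C@H](/C=C/c1ccccc1)C/C=C/[C@H](C)C[C@]1(C)C[C@H](C)C(O[Si](CC)(CC)CC)OO1 | intermediate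
20 | tert-butyl[(1-methoxyethenyl)oxy]dimethylsilane | C=C(OC)O[Si](C)(C)C(C)(C)C | starting material
21 | (4S,6R)-4,6-dimethyl-6-[(2R,3E,6S,7E)-2,6-dimethyl-8-phenylocta-3,7-dien-1-yl]-5,6-dihydro-4H-1,2-dioxin-2-ium trifluoromethanesulfonate | C[C@H](/C=C/c1ccccc1)C/C=C/[C@H](C)C[C@]1(C)C[C@H](C)C=[O+]O1.[O-]S(=O)(=O)C(F)(F)F | intermediate (not isolated)
22 | methyl 2-[(3S,4S,6R)-4,6-dimethyl-6-[(2R,3E,6S,7E)-2,6-dimethyl-8-phenylocta-3,7-dien-1-yl]-1,2-dioxan-3-yl]acetate | C[C@H](/C=C/c1ccccc1)C/C=C/[C@H](C)C[C@]1(C)C[C@H](C)[C@H](CC(=O)OC)OO1 | intermediate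
23 | 2-[(3S,4S,6R)-4,6-dimethyl-6-[(2R,3E,6S,7E)-2,6-dimethyl-8-phenylocta-3,7-dien-1-yl]-1,2-dioxan-3-yl]acetic acid | C[C@H](/C=C/c1ccccc1)C/C=C/[C@H](C)C[C@]1(C)C[C@H](C)[C@H](CC(=O)O)OO1 | target

**Total step count:** 11. **Longest linear sequence:** 8 steps (1, 2, 3, 4, 5, 9, 10, 11).

**Steps most likely to fail**

1. Step 9 (proposed new method). What may go wrong:
   - the peroxycarbenium ion may be captured by the chain alkenes, or the cyclopropane may be opened by adventitious acid, before the C–C bond forms;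
   - face selectivity at C6 may be poor, since it rests only on chain-versus-methyl discrimination;
   - C4 may erode through enol silyl ether formation from 18.

   Fallback with known chemistry, setting out from ketone 8 and rejoining at ester 22:
   - Kinetic deprotonation of 8 at the methyl group (LiN(i-Pr)2, THF, −78 °C) and O-triflation with PhNTf2 give (4R,5E,8S,9E)-4,8-dimethyl-10-phenyldeca-1,5,9-trien-2-yl trifluoromethanesulfonate F1.
   - Negishi coupling of F1 with commercial (R)-(3-methoxy-2-methyl-3-oxopropyl)zinc bromide (Pd(PPh3)4, LiCl, THF) gives methyl (2S,6R,7E,10S,11E)-2,6,10-trimethyl-4-methylidene-12-phenyldodeca-7,11-dienoate F2.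
   - i-Bu2AlH at −78 °C gives (2S,6R,7E,10S,11E)-2,6,10-trimethyl-4-methylidene-12-phenyldodeca-7,11-dienal F3, which is protected (HC(OMe)3, PPTS) as [(1E,3S,5E,7R,11S)-12,12-dimethoxy-3,7,11-trimethyl-9-methylidenedodeca-1,5-dien-1-yl]benzene F4.
   - Mukaiyama–Isayama hydroperoxysilylation (Co(acac)2, O2, Et3SiH) of the 1,1-disubstituted alkene, the alkene most reactive towards hydrogen-atom transfer, gives {[(2S,6R,7E,10S,11E)-1,1-dimethoxy-2,4,6,10-tetramethyl-12-phenyldodeca-7,11-dien-4-yl]peroxy}triethylsilane F5 as both C4 epimers.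
   - PPTS in methanol removes the silyl group and closes the hydroperoxide onto the acetal to give (4S,6R)-3-methoxy-4,6-dimethyl-6-[(2R,3E,6S,7E)-2,6-dimethyl-8-phenylocta-3,7-dien-1-yl]-1,2-dioxane F6 after separation from its C6 epimer.
   - F6 under the conditions of step 10 (methoxide as leaving group) gives 22.

2. Step 10. What may go wrong: loss of the C4 proton from the cyclic peroxycarbenium ion (enol ether formation and C4 epimerisation), Lewis-acid-induced heterolysis of the O–O bond (Hock-type fragmentation), or erosion of the axial selectivity.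

   Fallback, setting out from 19 and rejoining at 22:
   - HF·pyridine removes the silyl group to give the peroxy hemiacetal (4S,6R)-4,6-dimethyl-6-[(2R,3E,6S,7E)-2,6-dimethyl-8-phenylocta-3,7-dien-1-yl]-1,2-dioxan-3-ol F7.
   - Its open hydroperoxy aldehyde tautomer undergoes Horner–Wadsworth–Emmons olefination (trimethyl phosphonoacetate, LiCl, DBU) to methyl (2E,4S,6R,8R,9E,12S,13E)-6-hydroperoxy-4,6,8,12-tetramethyl-14-phenyltetradeca-2,9,13-trienoate F8.
   - Intramolecular oxa-Michael addition of the hydroperoxide (Et2NH, CF3CH2OH) closes the ring to 22, which is separated from its C3 epimer.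

3. Step 4. What may go wrong: over-exchange to the geminal dihydroperoxide, an unfavourable exchange equilibrium, or acid-promoted decomposition of the hydroperoxide.

   Fallback, setting out from ketal 9 and rejoining at 10:
   - Elimination of methanol (Me3SiOTf, i-Pr2NEt, CH2Cl2) gives the enol ether [(1E,3S,5E,7R)-9-methoxy-3,7-dimethyldeca-1,5,9-trien-1-yl]benzene F9 together with its internal double-bond isomers.
   - Markovnikov addition of anhydrous H2O2 (PPTS cat., Et2O, 0 °C) to every isomer gives the same hydroperoxy ketal 10 irreversibly and without release of methanol.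

**Further compounds**
F1 | step 9 | (4R,5E,8S,9E)-4,8-dimethyl-10-phenyldeca-1,5,9-trien-2-yl trifluoromethanesulfonate | C[C@H](/C=C/c1ccccc1)C/C=C/[C@H](C)CC(=C)OS(=O)(=O)C(F)(F)F
F2 | step 9 | methyl (2S,6R,7E,10S,11E)-2,6,10-trimethyl-4-methylidene-12-phenyldodeca-7,11-dienoate | C[C@H](/C=C/c1ccccc1)C/C=C/[C@H](C)CC(=C)C[C@H](C)C(=O)OC
F3 | step 9 | (2S,6R,7E,10S,11E)-2,6,10-trimethyl-4-methylidene-12-phenyldodeca-7,11-dienal | C[C@H](/C=C/c1ccccc1)C/C=C/[C@H](C)CC(=C)C[C@H](C)C=O
F4 | step 9 | [(1E,3S,5E,7R,11S)-12,12-dimethoxy-3,7,11-trimethyl-9-methylidenedodeca-1,5-dien-1-yl]benzene | C[C@H](/C=C/c1ccccc1)C/C=C/[C@H](C)CC(=C)C[C@H](C)C(OC)OC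
F5 | step 9 | {[(2S,6R,7E,10S,11E)-1,1-dimethoxy-2,4,6,10-tetramethyl-12-phenyldodeca-7,11-dien-4-yl]peroxy}triethylsilane, both C4 epimers | C[C@H](/C=C/c1ccccc1)C/C=C/[C@H](C)CC(C)(OO[Si](CC)(CC)CC)C[C@H](C)C(OC)OC
F6 | step 9 | (4S,6R)-3-methoxy-4,6-dimethyl-6-[(2R,3E,6S,7E)-2,6-dimethyl-8-phenylocta-3,7-dien-1-yl]-1,2-dioxane, both C3 anomers | C[C@H](/C=C/c1ccccc1)C/C=C/[C@H](C)C[C@]1(C)C[C@H](C)C(OC)OO1
F7 | step 10 | (4S,6R)-4,6-dimethyl-6-[(2R,3E,6S,7E)-2,6-dimethyl-8-phenylocta-3,7-dien-1-yl]-1,2-dioxan-3-ol, both C3 anomers | C[C@H](/C=C/c1ccccc1)C/C=C/[C@H](C)C[C@]1(C)C[C@H](C)C(O)OO1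
F8 | step 10 | methyl (2E,4S,6R,8R,9E,12S,13E)-6-hydroperoxy-4,6,8,12-tetramethyl-14-phenyltetradeca-2,9,13-trienoate | C[C@H](/C=C/c1ccccc1)C/C=C/[C@H](C)C[C@](OO)(C)C[C@H](C)/C=C/C(=O)OC
F9 | step 4 | [(1E,3S,5E,7R)-9-methoxy-3,7-dimethyldeca-1,5,9-trien-1-yl]benzene | C[C@H](/C=C/c1ccccc1)C/C=C/[C@H](C)CC(=C)OC
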